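Readings and results are calculated for substances that don't exist, noise included.

The constants first, since you can redo them by hand from the violet run. You asked for a quick number and suspected that each product costs two partners. We read the runs the same way: partner turns substrate into an unseen intermediate, and a second partner turns that into product.

the same everywhere: substrate 0.20 M

| charge | partner | remark | time |
|---|---|---|---|
| grey | 0.13 M | run made earlier |  |
| violet | 1.2 M | run made earlier |  |
| north-east | 0.120 M |  | 40 h |
| north-west | 0.500 M |  | 40 h |
| north | 0.800 M |  | 40 h |
| south | 0.400 M |  | 40 h |
| south-east | 0.100 M |  | 40 h |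
| east | 0.180 M |  | 40 h |

| run | time / h | product / % | substrate / % |
|---|---|---|---|
| grey | 2.50 | 1.0 | 62.7 |
| grey | 3.00 | 1.5 | 58.6 |
| grey | 5.00 | 2.6 | 46.5 |
| grey | 8.00 | 4.1 | 34.7 |
| grey | 12.0 | 4.4 | 24.9 |
| grey | 20.0 | 7.7 | 18.6 |
| grey | 30.0 | 6.8 | 11.8 |
| violet | 2.50 | 42.7 | 2.2 |
| violet | 3.00 | 48.6 | 1.4 |
| violet | 5.00 | 67.1 | 0.5 |
| violet | 8.00 | 78.8 | 0 |
| violet | 12.0 | 82.9 | 0.1 |
| violet | 20.0 | 87.6 | 0.2 |
| violet | 30.0 | 85.1 | 0 |

(each reading ± 1 percentage point)



- the flasks by amount of product, in percent of the substrate charged, highest first, at 40 h (north-east / north-west / north / south / south-east / east)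
- the amount of product, in percent of the substrate charged of the flask you put first, at 40 h
- the amount of product, in percent of the substrate charged of the flask you put last, at 40 h

In violet, substrate falls to 2.2% by 2.50 h. At a mean partner of 1.10 M, that reads as a first constant of 1.39 /M/h. Product averages 86.3% over the readings at 20.0 h and 30.0 h, and its approach to that plateau between 2.50 h and 5.00 h, at about 0.900 M of partner, reads as a second constant of 0.364 /M/h. Both carry the scatter.

The second constant divided by the first is our selectivity factor, 0.262. In our reading partner multiplies both rates, so when one rate is divided by the other, partner and time drop out. In that reading, partner splits between the two steps as factor × [intermediate] to [substrate], where [intermediate] is the unseen one. This gives us a rule rather than the forecast's numbers.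

The forecast is north > north-west > south > east > north-east > south-east, with 77% on top and 4.3% at the bottom, on the ground that “Yield should rise monotonically with partner”.

The simulation gives the same order, north > north-west > south > east > north-east > south-east, with north at 84.6% and south-east at 5.05%.

    intermediate B ⇌ intermediate C (K = 0.330, k = 1.10 × 10⁻⁴ /s)
    intermediate B → decomposed reagent (k = 1.90 × 10⁻⁵ /s)
    substrate + partner → intermediate A (k = 3.80 × 10⁻⁴ /M/s)
    partner + intermediate A ⇌ intermediate B (K = 160 /M, k = 1.30 × 10⁻⁵ /M/s)
    partner + intermediate A → product (k = 9.40 × 10⁻⁵ /M/s)
    substrate ⇌ dormant form (K = 4.00, k = 1.40 × 10⁻⁵ /s)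

South-east has not quite stopped. At 40.0 h it holds 1.4% of its partner, which equals 0.703% of the substrate charged, beside substrate 13.6% and intermediate A 37.8%. Our factor sends 42.2% of that partner to product, a gain of 0.3 percentage points, which makes 5.35% of product. At 400 h the simulation puts south-east's product at 5.34%, with partner at 0%. North's product moves further, to 87.8%.

One more flask, charged with 0.20 M of partner, holds 1.00 equiv of partner to substrate. Integrating the split as if its partner were spent, and leaving dormant form out, we reckon its product at 18.9%, the point where reckoned product equals reckoned remaining substrate. The simulation gives that flask 21.5% of product at 40.0 h, with 3.93% of its partner left.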